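**Retrosynthetic overview**
1. The target comes from an undeca-O-benzyl ether by hydrogenolysis. Ring C of unit 1 is closed last, at O1–C8a, by intramolecular aryl ether formation on a syn carbinol.
2. The strategy rests on the catechol ring B of unit 1. Its C1' (bonded to C2 of ring C of unit 1) and its C6' (bonded to C2' of the pyrogallol ring B of unit 2) are neighbours, and the ring is symmetric about its oxygen-bearing C3' and C4'. Both carbon–carbon bonds are therefore cut at once, to the symmetric 4,5-bis(benzyloxy)benzyne, the C2' arylmagnesium of the complete unit 2 flavan, and an (R)-α-benzyloxy aldehyde that carries ring A of unit 1.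
3. The 2'-bromo flavan of unit 2 is made from the same aldehyde: chelation-controlled addition of a 2-bromoarylmagnesium, then copper-catalysed closure of ring C of unit 2.
4. The aldehyde comes from an Evans glycolate alkylation with a 2,4-bis(benzyloxy)-6-bromobenzyl bromide. C3 of both units derives from the auxiliary, C2 of both units from Cram chelation.
5. Order of ring formation: ring C of unit 2 (step 13), then the two skeletal bonds at ring B of unit 1 without ring closure (step 15), then ring C of unit 1 (step 16).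

Key step: step 15

Assumption: the structure as drawn fixes only the four sp3 stereocentres and not the sense of the biaryl axis, so the route does not control that axis and compounds 29 to 31 are taken as whatever rotamer mixture about this bond is formed (to be separated at 30 if the rotamers prove configurationally stable).

**Route**

Step 1
Reactants: 1 5-bromoresorcinol
Product: 2 1,3-bis(benzyloxy)-5-bromobenzene
Conditions: BnBr, K2CO3, DMF, 60 °C
Reagents that add atoms: benzyl bromide, BrCc1ccccc1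
Why: Williamson ether synthesis on both phenols; the aryl bromide is inert to carbonate and benzyl bromide.

Step 2
Reactants: 2 1,3-bis(benzyloxy)-5-bromobenzene
Product: 4 2,4-bis(benzyloxy)-6-bromobenzaldehyde, via aryliminium chloride 3 (not isolated)
Conditions: POCl3, DMF, 0 to 80 °C; then H2O, rt
Reagents that add atoms: N,N-dimethylformamide, CN(C)C=O; water, O
Why: Vilsmeier–Haack formylation should go mainly at the carbon between bromine and one benzyloxy group (ortho to one ether, para to the other), as is usual for 1-bromo-3,5-dialkoxybenzenes; the minor isomer formylated between the two ethers would be removed by crystallisation.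

Step 3
Reactants: 4 2,4-bis(benzyloxy)-6-bromobenzaldehyde
Product: 5 [2,4-bis(benzyloxy)-6-bromophenyl]methanol
Conditions: NaBH4, THF/MeOH, 0 °C
Reagents that add atoms: none
Why: Borohydride reduction of an aryl aldehyde; aryl bromide and benzyl ethers are not touched.

Step 4
Reactants: 5 [2,4-bis(benzyloxy)-6-bromophenyl]methanol
Product: 6 1,5-bis(benzyloxy)-3-bromo-2-(bromomethyl)benzene
Conditions: PBr3, Et2O, 0 °C; used at once without chromatography
Reagents that add atoms: phosphorus tribromide, BrP(Br)Br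
Why: Bromide displaces the phosphite ester of the benzylic alcohol; the electron-rich benzylic bromide is labile and is therefore carried straight into step 6.

Step 5
Reactants: 7 (S)-4-benzyloxazolidin-2-one; 8 (benzyloxy)acetyl chloride
Product: 10 (S)-4-benzyl-3-[(benzyloxy)acetyl]oxazolidin-2-one, via lithiated oxazolidinone 9 (not isolated)
Conditions: n-BuLi, THF, −78 °C; then 8, −78 to 0 °C
Reagents that add atoms: none
Why: N-acylation of the lithium salt of the Evans auxiliary with an acid chloride.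

Step 6
Reactants: 10 (S)-4-benzyl-3-[(benzyloxy)acetyl]oxazolidin-2-one; 6 1,5-bis(benzyloxy)-3-bromo-2-(bromomethyl)benzene
Product: 12 (S)-4-benzyl-3-{(R)-2-(benzyloxy)-3-[2,4-bis(benzyloxy)-6-bromophenyl]propanoyl}oxazolidin-2-one, via sodium Z-enolate 11 (not isolated)
Conditions: NaN(SiMe3)2, THF, −78 °C; then 6, −78 to −45 °C
Reagents that add atoms: none
Why: Evans asymmetric alkylation of the chelated sodium Z-glycolate enolate; the 4-benzyl group of the auxiliary blocks one face, the benzylic bromide enters anti to it, and the new centre (later C3 of both flavan units) is set as R.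

Step 7
Reactants: 12 (S)-4-benzyl-3-{(R)-2-(benzyloxy)-3-[2,4-bis(benzyloxy)-6-bromophenyl]propanoyl}oxazolidin-2-one
Product: 13 (R)-2-(benzyloxy)-3-[2,4-bis(benzyloxy)-6-bromophenyl]propan-1-ol
Conditions: LiBH4, MeOH (1 equiv), THF, 0 °C
Reagents that add atoms: none
Why: Reductive cleavage of the N-acyl oxazolidinone at the exocyclic carbonyl; the α-centre is not enolised and the auxiliary is recovered.

Step 8
Reactants: 13 (R)-2-(benzyloxy)-3-[2,4-bis(benzyloxy)-6-bromophenyl]propan-1-ol
Product: 14 (R)-2-(benzyloxy)-3-[2,4-bis(benzyloxy)-6-bromophenyl]propanal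
Conditions: Dess–Martin periodinane, pyridine, CH2Cl2, 0 °C to rt; used crude
Reagents that add atoms: none
Why: Dess–Martin oxidation under buffered conditions, which should not epimerise the α-benzyloxy aldehyde.

Step 9
Reactants: 15 5-iodo-1,2,3-trimethoxybenzene
Product: 16 5-iodobenzene-1,2,3-triol
Conditions: BBr3, CH2Cl2, −78 °C to rt; then H2O
Reagents that add atoms: none
Why: Lewis-acid cleavage of aryl methyl ethers; the aryl iodide is stable to BBr3.

Step 10
Reactants: 16 5-iodobenzene-1,2,3-triol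
Product: 17 1,2,3-tris(benzyloxy)-5-iodobenzene
Conditions: BnBr, K2CO3, DMF, 50 °C, argon
Reagents that add atoms: benzyl bromide, BrCc1ccccc1
Why: Williamson ether synthesis; argon keeps the pyrogallol from air oxidation until it is fully alkylated.

Step 11
Reactants: 17 1,2,3-tris(benzyloxy)-5-iodobenzene
Product: 18 1,2,3-tris(benzyloxy)-4-bromo-5-iodobenzene
Conditions: NBS (1.05 equiv), MeCN, 0 °C to rt, dark
Reagents that add atoms: N-bromosuccinimide, O=C1CCC(=O)N1Br
Why: Electrophilic aromatic bromination; the only free positions (C4 and C6, equivalent) are ortho and para to benzyloxy groups, and the first bromine deactivates the ring against a second.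

Step 12
Reactants: 18 1,2,3-tris(benzyloxy)-4-bromo-5-iodobenzene; 14 (R)-2-(benzyloxy)-3-[2,4-bis(benzyloxy)-6-bromophenyl]propanal
Product: 20 (1R,2R)-2-(benzyloxy)-3-[2,4-bis(benzyloxy)-6-bromophenyl]-1-[3,4,5-tris(benzyloxy)-2-bromophenyl]propan-1-ol, via [3,4,5-tris(benzyloxy)-2-bromophenyl]magnesium chloride 19 (not isolated)
Conditions: 18, iPrMgCl·LiCl (0.98 equiv), THF, −30 °C; then added to 14 and MgBr2·OEt2 in CH2Cl2, −78 to −40 °C; aq NH4Cl
Reagents that add atoms: none
Why: Iodine–magnesium exchange is much faster than bromine–magnesium exchange and the 2-bromoarylmagnesium 19 is expected to keep its bromine at these temperatures; Grignard addition to 14 through the five-membered magnesium chelate of carbonyl and α-benzyloxy oxygens (Cram chelate control) delivers the aryl group anti to the arylmethyl substituent and sets C2 of unit 2 as R (syn carbinol).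

Step 13
Reactants: 20 (1R,2R)-2-(benzyloxy)-3-[2,4-bis(benzyloxy)-6-bromophenyl]-1-[3,4,5-tris(benzyloxy)-2-bromophenyl]propan-1-ol
Product: 21 (2R,3R)-3,5,7-tris(benzyloxy)-2-[3,4,5-tris(benzyloxy)-2-bromophenyl]chroman
Conditions: CuI (20 mol%), 3,4,7,8-tetramethyl-1,10-phenanthroline (40 mol%), Cs2CO3, toluene, 110 °C
Reagents that add atoms: none
Why: Ullmann-type copper-catalysed intramolecular O-arylation closes the six-membered ring C of unit 2 at the ring A bromide (the ring B bromide could only give a four-membered ring and is flanked on both sides); no bond at C2 or C3 is broken, so the 2,3-cis (2R,3R) configuration is retained.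

Step 14
Reactants: 22 4,5-dibromocatechol
Product: 23 1,2-bis(benzyloxy)-4,5-dibromobenzene
Conditions: BnBr, K2CO3, DMF, 60 °C
Reagents that add atoms: benzyl bromide, BrCc1ccccc1
Why: Williamson ether synthesis on both phenols.

Step 15
Reactants: 21 (2R,3R)-3,5,7-tris(benzyloxy)-2-[3,4,5-tris(benzyloxy)-2-bromophenyl]chroman; 23 1,2-bis(benzyloxy)-4,5-dibromobenzene; 14 (R)-2-(benzyloxy)-3-[2,4-bis(benzyloxy)-6-bromophenyl]propanal
Product: 29 (1R,2R)-2-(benzyloxy)-3-[2,4-bis(benzyloxy)-6-bromophenyl]-1-{4,5-bis(benzyloxy)-2-[2,3,4-tris(benzyloxy)-6-((2R,3R)-3,5,7-tris(benzyloxy)chroman-2-yl)phenyl]phenyl}propan-1-ol, via unit 2 aryllithium 24 (not isolated), via unit 2 arylmagnesium bromide 25 (not isolated), via 2-bromo-4,5-bis(benzyloxy)phenylmagnesium chloride 26 (not isolated), via 4,5-bis(benzyloxy)benzyne 27 (not isolated), via 2-biarylmagnesium bromide 28 (not isolated)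
Conditions: 21, t-BuLi (2 equiv), THF, −78 °C; MgBr2·OEt2, −78 to 0 °C; then 26 (made apart from 23 and iPrMgCl·LiCl, THF, −15 °C, kept cold) added slowly at 50 °C; then −78 °C, added to 14 and MgBr2·OEt2 in CH2Cl2, −78 to −20 °C; aq NH4Cl
Reagents that add atoms: none
Why: Bromine–magnesium exchange on 23 gives 26, which loses MgBrCl as it enters the warm solution and forms the symmetric aryne 27; the di-ortho-substituted Grignard 25 adds across the strained triple bond, so the crowded biaryl bond C6' (ring B of unit 1)–C2' (ring B of unit 2) is made by carbomagnesiation and not by a reductive elimination, and the new carbon–magnesium bond of 28 sits at C1' of the catechol ring. The closest known reaction type is the addition of arylmagnesium halides to arynes with electrophilic trapping of the 2-biarylmagnesium (the way dialkylbiarylphosphines are made), here with an aldehyde as the trap. No ring closes in this step. The new stereocentre, C2 of unit 1, is set as R by the Cram chelate: magnesium bridges the carbonyl and α-benzyloxy oxygens of 14 and the biaryl group is delivered to the face anti to the arylmethyl substituent, which gives the syn (1R,2R) carbinol. Regiochemistry does not arise because 27 is symmetric about its two benzyloxy-bearing carbons; the aryne must meet 25 and not its own precursor 26, which is secured by having all of 25 present and feeding 26 in slowly, and 14 is added only after all 26 has eliminated. The aryl bromide of 14, the benzyl ethers and the benzylic C2–O1 bond of unit 2 should be inert to arylmagnesium reagents under these conditions.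

Step 16
Reactants: 29 (1R,2R)-2-(benzyloxy)-3-[2,4-bis(benzyloxy)-6-bromophenyl]-1-{4,5-bis(benzyloxy)-2-[2,3,4-tris(benzyloxy)-6-((2R,3R)-3,5,7-tris(benzyloxy)chroman-2-yl)phenyl]phenyl}propan-1-ol
Product: 30 undeca-O-benzyl degalloyl theasinensin F
Conditions: CuI (20 mol%), 3,4,7,8-tetramethyl-1,10-phenanthroline (40 mol%), Cs2CO3, toluene, 110 °C
Reagents that add atoms: none
Why: The same Ullmann-type intramolecular O-arylation as in step 13 closes the six-membered ring C of unit 1 at O1–C8a; the carbinol carbon keeps its four bonds, so C2 is retained as R and the 2,3-cis relationship follows from the syn carbinol.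

Step 17
Reactants: 30 undeca-O-benzyl degalloyl theasinensin F
Product: 31 degalloyl theasinensin F
Conditions: H2 (1 atm), Pd(OH)2/C, THF/MeOH, rt; filtration and work-up under argon
Reagents that add atoms: none
Why: Catalytic hydrogenolysis of eleven benzyl ethers; the two chroman C2–O1 bonds are cyclic benzylic aryl ethers that should cleave much more slowly than O-benzyl groups under these neutral conditions, and no stereocentre is involved.

**Compound list**
1 | 5-bromoresorcinol | Oc1cc(O)cc(Br)c1 | starting material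
2 | 1,3-bis(benzyloxy)-5-bromobenzene | Brc1cc(OCc2ccccc2)cc(OCc2ccccc2)c1 | intermediate
3 | N-[2,4-bis(benzyloxy)-6-bromobenzylidene]-N-methylmethanaminium chloride | C[N+](C)=Cc1c(Br)cc(OCc2ccccc2)cc1OCc2ccccc2.[Cl-] | intermediate
4 | 2,4-bis(benzyloxy)-6-bromobenzaldehyde | O=Cc1c(Br)cc(OCc2ccccc2)cc1OCc2ccccc2 | intermediate
5 | [2,4-bis(benzyloxy)-6-bromophenyl]methanol | OCc1c(Br)cc(OCc2ccccc2)cc1OCc2ccccc2 | intermediate
6 | 1,5-bis(benzyloxy)-3-bromo-2-(bromomethyl)benzene | BrCc1c(Br)cc(OCc2ccccc2)cc1OCc2ccccc2 | intermediate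
7 | (S)-4-benzyloxazolidin-2-one | O=C1N[C@@H](Cc2ccccc2)CO1 | starting material
8 | (benzyloxy)acetyl chloride | O=C(Cl)COCc1ccccc1 | starting material
9 | lithium salt of (S)-4-benzyloxazolidin-2-one | O=C1N([Li])[C@@H](Cc2ccccc2)CO1 | intermediate
10 | (S)-4-benzyl-3-[(benzyloxy)acetyl]oxazolidin-2-one | O=C(COCc1ccccc1)N1[C@@H](Cc2ccccc2)COC1=O | intermediate
11 | sodium Z-enolate of 10 | [Na+].[O-]/C(=C\OCc1ccccc1)N1[C@@H](Cc2ccccc2)COC1=O | intermediate
12 | (S)-4-benzyl-3-{(R)-2-(benzyloxy)-3-[2,4-bis(benzyloxy)-6-bromophenyl]propanoyl}oxazolidin-2-one | O=C([C@H](OCc1ccccc1)Cc1c(Br)cc(OCc2ccccc2)cc1OCc2ccccc2)N1[C@@H](Cc2ccccc2)COC1=O | intermediate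
13 | (R)-2-(benzyloxy)-3-[2,4-bis(benzyloxy)-6-bromophenyl]propan-1-ol | OC[C@H](OCc1ccccc1)Cc1c(Br)cc(OCc2ccccc2)cc1OCc2ccccc2 | intermediate
14 | (R)-2-(benzyloxy)-3-[2,4-bis(benzyloxy)-6-bromophenyl]propanal | O=C[C@H](OCc1ccccc1)Cc1c(Br)cc(OCc2ccccc2)cc1OCc2ccccc2 | intermediate
15 | 5-iodo-1,2,3-trimethoxybenzene | COc1cc(I)cc(OC)c1OC | starting material
16 | 5-iodobenzene-1,2,3-triol | Oc1cc(I)cc(O)c1O | intermediate
17 | 1,2,3-tris(benzyloxy)-5-iodobenzene | Ic1cc(OCc2ccccc2)c(OCc2ccccc2)c(OCc2ccccc2)c1 | intermediate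
18 | 1,2,3-tris(benzyloxy)-4-bromo-5-iodobenzene | Ic1cc(OCc2ccccc2)c(OCc2ccccc2)c(OCc2ccccc2)c1Br | intermediate
19 | [3,4,5-tris(benzyloxy)-2-bromophenyl]magnesium chloride | Cl[Mg]c1cc(OCc2ccccc2)c(OCc2ccccc2)c(OCc2ccccc2)c1Br | intermediate
20 | (1R,2R)-2-(benzyloxy)-3-[2,4-bis(benzyloxy)-6-bromophenyl]-1-[3,4,5-tris(benzyloxy)-2-bromophenyl]propan-1-ol | O[C@H](c1cc(OCc2ccccc2)c(OCc2ccccc2)c(OCc2ccccc2)c1Br)[C@H](OCc1ccccc1)Cc1c(Br)cc(OCc2ccccc2)cc1OCc2ccccc2 | intermediate
21 | (2R,3R)-3,5,7-tris(benzyloxy)-2-[3,4,5-tris(benzyloxy)-2-bromophenyl]chroman | Brc1c([C@H]3Oc4cc(OCc5ccccc5)cc(OCc5ccccc5)c4C[C@H]3OCc5ccccc5)cc(OCc5ccccc5)c(OCc5ccccc5)c1OCc5ccccc5 | intermediate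
22 | 4,5-dibromocatechol | Oc1cc(Br)c(Br)cc1O | starting material
23 | 1,2-bis(benzyloxy)-4,5-dibromobenzene | Brc1cc(OCc2ccccc2)c(OCc2ccccc2)cc1Br | intermediate
24 | unit 2 aryllithium: {2,3,4-tris(benzyloxy)-6-[(2R,3R)-3,5,7-tris(benzyloxy)chroman-2-yl]phenyl}lithium | [Li]c1c([C@H]3Oc4cc(OCc5ccccc5)cc(OCc5ccccc5)c4C[C@H]3OCc5ccccc5)cc(OCc5ccccc5)c(OCc5ccccc5)c1OCc5ccccc5 | intermediate
25 | unit 2 arylmagnesium bromide: {2,3,4-tris(benzyloxy)-6-[(2R,3R)-3,5,7-tris(benzyloxy)chroman-2-yl]phenyl}magnesium bromide | Br[Mg]c1c([C@H]3Oc4cc(OCc5ccccc5)cc(OCc5ccccc5)c4C[C@H]3OCc5ccccc5)cc(OCc5ccccc5)c(OCc5ccccc5)c1OCc5ccccc5 | intermediate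
26 | [4,5-bis(benzyloxy)-2-bromophenyl]magnesium chloride | Cl[Mg]c1cc(OCc2ccccc2)c(OCc2ccccc2)cc1Br | intermediate
27 | 4,5-bis(benzyloxy)benzyne | C1#CC=C(OCc2ccccc2)C(OCc2ccccc2)=C1 | intermediate
28 | 2-biarylmagnesium bromide: {4,5-bis(benzyloxy)-2-[2,3,4-tris(benzyloxy)-6-((2R,3R)-3,5,7-tris(benzyloxy)chroman-2-yl)phenyl]phenyl}magnesium bromide | Br[Mg]c1cc(OCc5ccccc5)c(OCc5ccccc5)cc1-c1c([C@H]3Oc4cc(OCc5ccccc5)cc(OCc5ccccc5)c4C[C@H]3OCc5ccccc5)cc(OCc5ccccc5)c(OCc5ccccc5)c1OCc5ccccc5 | intermediate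
29 | (1R,2R)-2-(benzyloxy)-3-[2,4-bis(benzyloxy)-6-bromophenyl]-1-{4,5-bis(benzyloxy)-2-[2,3,4-tris(benzyloxy)-6-((2R,3R)-3,5,7-tris(benzyloxy)chroman-2-yl)phenyl]phenyl}propan-1-ol (syn carbinol; unit 2 complete; unit 1 open at O1–C8a) | O[C@H](c1cc(OCc5ccccc5)c(OCc5ccccc5)cc1-c1c([C@H]3Oc4cc(OCc5ccccc5)cc(OCc5ccccc5)c4C[C@H]3OCc5ccccc5)cc(OCc5ccccc5)c(OCc5ccccc5)c1OCc5ccccc5)[C@H](OCc5ccccc5)Cc1c(Br)cc(OCc5ccccc5)cc1OCc5ccccc5 | intermediate
30 | undeca-O-benzyl degalloyl theasinensin F: (2R,3R)-3,5,7-tris(benzyloxy)-2-{4,5-bis(benzyloxy)-2-[2,3,4-tris(benzyloxy)-6-((2R,3R)-3,5,7-tris(benzyloxy)chroman-2-yl)phenyl]phenyl}chroman | O(Cc5ccccc5)c1cc(OCc5ccccc5)c2c(c1)O[C@H](c1cc(OCc5ccccc5)c(OCc5ccccc5)cc1-c1c([C@H]3Oc4cc(OCc5ccccc5)cc(OCc5ccccc5)c4C[C@H]3OCc5ccccc5)cc(OCc5ccccc5)c(OCc5ccccc5)c1OCc5ccccc5)[C@H](OCc5ccccc5)C2 | intermediate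
31 | degalloyl theasinensin F | Oc1cc(O)c2c(c1)O[C@H](c1cc(O)c(O)cc1-c1c([C@H]3Oc4cc(O)cc(O)c4C[C@H]3O)cc(O)c(O)c1O)[C@H](O)C2 | target

**Count and risk**
Total step count: 17. Longest linear sequence: 12 steps (steps 1, 2, 3, 4, 6, 7, 8, 12, 13, 15, 16, 17).

The three steps most likely to fail:

Step 15. The carbomagnesiation by the di-ortho-substituted Grignard 25 may be slower than attack of 26 on the aryne, so that 27 is lost to oligomerisation, or the crowded 28 may enolise 14 instead of adding to it. The fallback sets out from 21 and comes back to the route at 29. Bromine–lithium exchange on 21 (t-BuLi, THF, −78 °C) and quench with 2-isopropoxy-4,4,5,5-tetramethyl-1,3,2-dioxaborolane should give the pinacol boronate (2R,3R)-3,5,7-tris(benzyloxy)-2-[3,4,5-tris(benzyloxy)-2-(4,4,5,5-tetramethyl-1,3,2-dioxaborolan-2-yl)phenyl]chroman F1. Suzuki–Miyaura coupling of F1 with an excess of 23 (Pd(OAc)2, 2-dicyclohexylphosphino-2',6'-dimethoxybiphenyl, K3PO4, toluene/H2O, 90 °C) should give the 2-bromobiaryl (2R,3R)-3,5,7-tris(benzyloxy)-2-{3,4,5-tris(benzyloxy)-2-[4,5-bis(benzyloxy)-2-bromophenyl]phenyl}chroman F2. Bromine–lithium exchange on F2 (t-BuLi, −78 °C) and transmetalation with MgBr2·OEt2 then give 28, which is added to the MgBr2 complex of 14 as in step 15 to reach 29. The biaryl bond is thus made by cross-coupling, and the aldehyde addition becomes a separate operation.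

Step 16. The alkoxide next to the tri-ortho-substituted biaryl may bind copper poorly, so that C–O coupling is slow and hydrodebromination or oxidation of the carbinol competes. The fallback sets out from 29 and comes back at 30. Miyaura borylation of the aryl bromide (bis(pinacolato)diboron, PdCl2(dppf) with dppf = 1,1'-bis(diphenylphosphino)ferrocene, KOAc, dioxane, 90 °C) should give the pinacol boronate (1R,2R)-2-(benzyloxy)-3-[2,4-bis(benzyloxy)-6-(4,4,5,5-tetramethyl-1,3,2-dioxaborolan-2-yl)phenyl]-1-{4,5-bis(benzyloxy)-2-[2,3,4-tris(benzyloxy)-6-((2R,3R)-3,5,7-tris(benzyloxy)chroman-2-yl)phenyl]phenyl}propan-1-ol F3. Oxidative intramolecular etherification of F3 with copper diacetate (Cu(OAc)2, pyridine, 4 Å molecular sieves, CH2Cl2, rt; Chan–Lam coupling) forms the same O1–C8a bond at room temperature and again leaves C2 untouched.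

Step 12. THF and LiCl may compete with the α-benzyloxy group for magnesium, so that chelation is incomplete and facial selectivity is poor. The fallback sets out from 20 (as its diastereomer mixture) and comes back at 20. Dess–Martin oxidation should give the ketone (R)-2-(benzyloxy)-3-[2,4-bis(benzyloxy)-6-bromophenyl]-1-[3,4,5-tris(benzyloxy)-2-bromophenyl]propan-1-one F4. Reduction of F4 with LiBH(s-Bu)3 (THF, −78 °C) under Felkin–Anh, non-chelation control should deliver hydride to the face that gives the syn (1R,2R) carbinol 20.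

**Further compounds**
F1 | step 15 | (2R,3R)-3,5,7-tris(benzyloxy)-2-[3,4,5-tris(benzyloxy)-2-(4,4,5,5-tetramethyl-1,3,2-dioxaborolan-2-yl)phenyl]chroman | CC1(C)OB(OC1(C)C)c1c([C@H]3Oc4cc(OCc5ccccc5)cc(OCc5ccccc5)c4C[C@H]3OCc5ccccc5)cc(OCc5ccccc5)c(OCc5ccccc5)c1OCc5ccccc5
F2 | step 15 | (2R,3R)-3,5,7-tris(benzyloxy)-2-{3,4,5-tris(benzyloxy)-2-[4,5-bis(benzyloxy)-2-bromophenyl]phenyl}chroman | Brc1cc(OCc5ccccc5)c(OCc5ccccc5)cc1-c1c([C@H]3Oc4cc(OCc5ccccc5)cc(OCc5ccccc5)c4C[C@H]3OCc5ccccc5)cc(OCc5ccccc5)c(OCc5ccccc5)c1OCc5ccccc5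
F3 | step 16 | (1R,2R)-2-(benzyloxy)-3-[2,4-bis(benzyloxy)-6-(4,4,5,5-tetramethyl-1,3,2-dioxaborolan-2-yl)phenyl]-1-{4,5-bis(benzyloxy)-2-[2,3,4-tris(benzyloxy)-6-((2R,3R)-3,5,7-tris(benzyloxy)chroman-2-yl)phenyl]phenyl}propan-1-ol | O[C@H](c1cc(OCc5ccccc5)c(OCc5ccccc5)cc1-c1c([C@H]3Oc4cc(OCc5ccccc5)cc(OCc5ccccc5)c4C[C@H]3OCc5ccccc5)cc(OCc5ccccc5)c(OCc5ccccc5)c1OCc5ccccc5)[C@H](OCc5ccccc5)Cc1c(B2OC(C)(C)C(C)(C)O2)cc(OCc5ccccc5)cc1OCc5ccccc5
F4 | step 12 | (R)-2-(benzyloxy)-3-[2,4-bis(benzyloxy)-6-bromophenyl]-1-[3,4,5-tris(benzyloxy)-2-bromophenyl]propan-1-one | O=C(c1cc(OCc2ccccc2)c(OCc2ccccc2)c(OCc2ccccc2)c1Br)[C@H](OCc1ccccc1)Cc1c(Br)cc(OCc2ccccc2)cc1OCc2ccccc2
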